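The cyclohexene ring is read as a desymmetrised quinone monoketal. The enamine α-carbon is the dienone carbonyl, the enamine β-carbon (azepine junction) its α-carbon, and CH(Et) its β-carbon. The carbinol CH(OH) is the ketal carbon, and the untouched enone becomes the lactone CH and the spiro C–O carbon. One copper-catalysed operation adds ethyl to one enone of 4,4-dimethoxycyclohexa-2,5-dienone and alkylates the zinc enolate with a four-carbon propargylic bromide. This fixes absolute configuration, ethyl group and azepine chain. The far end of that bromide is a silyl ether rather than a second halide, which could not outlive the later enolate and hydrogenation steps.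

Key step: step 3

Numbering used below: the carbocycle is numbered C1–C6 as in cyclohexenone 7.
- C1 = C=O, later the enamine α-carbon
- C2 = chain-bearing carbon, later the enamine β-carbon
- C3 = CHEt
- C4 = ketal, later the carbinol
- C5 = CH bearing the propionate arm
- C6 = later the spiro C–O carbon
- Cα = CHMe of the arm

Assumption 1: the ligand antipode is assigned by analogy with the sense known for cyclohexenone. Both antipodes are sold, so the other one is used if the sense on 4 is opposite.

Assumption 2: compounds 10–13 are carried as Cα epimers, so their SMILES leave that centre open. Step 8 fixes it.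

Step 1
Reactants: 1 but-2-yne-1,4-diol
Product: 2 4-(tert-butyldimethylsilyloxy)but-2-yn-1-ol
Conditions: NaH (1.0 equiv), THF, 0 °C; TBSCl (1.0 equiv), rt
Reagents that add atoms: tert-butyldimethylsilyl chloride CC(C)(C)[Si](C)(C)Cl
Why: O-silylation of the sparingly soluble monosodium alkoxide, which limits bis-silylation; no stereocentre is involved.

Step 2
Reactants: 2 4-(tert-butyldimethylsilyloxy)but-2-yn-1-ol
Product: 3 (4-bromobut-2-ynyloxy)(tert-butyl)dimethylsilane
Conditions: CBr4, PPh3, CH2Cl2, 0 °C
Reagents that add atoms: carbon tetrabromide BrC(Br)(Br)Br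
Why: Appel reaction, in which bromide displaces the alkoxyphosphonium group at a primary propargylic carbon under neutral conditions that leave the silyl ether intact.

Step 3
Reactants: 4 4,4-dimethoxycyclohexa-2,5-dien-1-one; 5 diethylzinc; 3 (4-bromobut-2-ynyloxy)(tert-butyl)dimethylsilane
Product: 7 (2S,3S)-2-[4-(tert-butyldimethylsilyloxy)but-2-ynyl]-3-ethyl-4,4-dimethoxycyclohex-5-en-1-one, via ethylzinc dienolate 6 (not isolated)
Conditions: Cu(OTf)2 (2 mol %), (R,S,S)-binaphthol bis(1-phenylethyl)amine phosphoramidite (4 mol %), 5 (1.1 equiv), toluene, −25 °C; then 3 (1.5 equiv), DMPU, −25 to 0 °C; aq NH4Cl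
Reagents that add atoms: none
Why: Transmetalation from 5 gives a phosphoramidite-bound ethylcopper(I) species that π-complexes one of the two homotopic enones of 4 and transfers ethyl (oxidative addition, reductive elimination), leaving ethylzinc dienolate 6, which after addition of DMPU is C-alkylated in an SN2 step by propargylic bromide 3 in the same flask. The closest known reaction type is the copper–phosphoramidite-catalysed asymmetric conjugate addition of dialkylzincs to cyclohexadienone monoketals, joined to the three-component trapping of a metal enolate by a propargylic halide. No ring is closed. C3 is controlled by the ligand, which selects the enone face; C2 is controlled by the substrate, since the bromide approaches anti to the adjacent ethyl group, and the trans isomer is also the thermodynamic one. The step needs mono-addition (6 is no acceptor and 5 is used in slight excess only), C- rather than O-alkylation and SN2 rather than SN2′ attack (soft zinc enolate, unhindered primary propargylic carbon) and a single alkylation (only one C–Br bond in 3).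

Step 4
Reactants: 8 propanoic acid
Product: 9 1,1-bis(trimethylsilyloxy)prop-1-ene
Conditions: LDA (2.2 equiv), THF, −78 to 0 °C; TMSCl (2.4 equiv); distillation
Reagents that add atoms: chlorotrimethylsilane C[Si](C)(C)Cl
Why: Double deprotonation of the acid and O,O-bis-silylation of the enediolate (ketene acetal formation); the symmetric acetal has no E/Z isomers.

Step 5
Reactants: 7 enone from step 3; 9 1,1-bis(trimethylsilyloxy)prop-1-ene
Product: 10 bis-silyl Michael adduct (C1=C6 trimethylsilyl enol ether; CH(CH3)CO2SiMe3 arm on C5 trans to the C3 ethyl group; Cα epimers)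
Conditions: 9 (1.5 equiv), MeCN, 55 °C; evaporation, used crude
Reagents that add atoms: none
Why: Uncatalysed Mukaiyama–Michael addition with silyl transfer in a polar solvent, chosen so that no Lewis acid touches the ketal; axial attack on the half-chair with equatorial ethyl places the arm on C5 trans to the C3 ethyl group, the usual outcome for 5-substituted cyclohexenones.

Step 6
Reactants: 10 bis-silyl Michael adduct
Product: 12 cis-fused keto γ-lactone with alkyne chain (C6–O and C5–Cα on the same face; Cα epimers), via α-bromo ketone silyl ester 11 (not isolated)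
Conditions: NBS (1.05 equiv), THF, −78 to 0 °C; then sat. aq NaHCO3, rt
Reagents that add atoms: none
Why: Regiospecific bromination of the enol silane at C6 anti to the arm, then 5-exo-tet SN2 displacement of the α-bromo ketone by the liberated carboxylate with inversion, so that oxygen ends cis to the arm without passage through an enediol.

Step 7
Reactants: 12 cis-fused keto γ-lactone with alkyne chain
Product: 13 cis-fused keto γ-lactone with saturated 4-(silyloxy)butyl chain (Cα epimers)
Conditions: H2 (1 atm), 10% Pd/C, EtOAc, rt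
Reagents that add atoms: none
Why: Heterogeneous hydrogenation of the alkyne to the alkane; a propargylic silyl ether in EtOAc is not hydrogenolysed, and ketone, ketal and lactone are inert.

Step 8
Reactants: 13 cis-fused keto γ-lactone (Cα epimers)
Product: 15 single Cα epimer of the keto γ-lactone (Cα–H cis to C5–H; methyl cis to C4), via dilithium bis-enolate 14 (not isolated)
Conditions: LDA (2.3 equiv), THF, −78 °C; AcOH (excess) in THF, −78 °C
Reagents that add atoms: none
Why: Deprotonation and kinetic reprotonation: the first equivalent masks the ketone as its C1–C6 enolate, the second forms the lactone enolate, and the proton reaches Cα (and C6) from the convex face anti to the ketal-bearing C4, which gives the target configuration although it is the less stable epimer.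

Step 9
Reactants: 16 tert-butyl (4R)-4-formyl-2,2-dimethyl-1,3-oxazolidine-3-carboxylate (D-serine-derived); 17 ethyl 2-(bromomethyl)acrylate
Product: 20 tert-butyl (4R)-2,2-dimethyl-4-[(2S)-4-methylidene-5-oxooxolan-2-yl]-1,3-oxazolidine-3-carboxylate, via allylzinc bromide 18 (not isolated), via zinc alkoxide 19 (not isolated)
Conditions: activated Zn dust, THF, rt to 45 °C; aq NH4Cl; chromatography
Reagents that add atoms: none
Why: Dreiding–Schmidt reaction (Reformatsky-type allylation followed by lactonisation); under non-chelation control the allylzinc attacks anti to the C–N bond of the N,O-acetonide aldehyde and gives the anti amino alcohol (new CH–O centre S), the syn isomer being removed by chromatography.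

Step 10
Reactants: 20 α-methylene lactone
Product: 21 tert-butyl (4R)-2,2-dimethyl-4-[(2S,4S)-4-methyl-5-oxooxolan-2-yl]-1,3-oxazolidine-3-carboxylate
Conditions: H2 (1 atm), 10% Pd/C, EtOAc, rt
Reagents that add atoms: none
Why: Catalytic hydrogenation of the exocyclic alkene from the lactone face opposite the bulky oxazolidine gives the cis-2,4-disubstituted lactone (new CHMe centre S).

Step 11
Reactants: 21 methyl lactone acetonide
Product: 22 tert-butyl N-[(1R)-2-hydroxy-1-[(2S,4S)-4-methyl-5-oxooxolan-2-yl]ethyl]carbamate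
Conditions: AcOH–H2O 4:1, 40 °C
Reagents that add atoms: none
Why: Mild acid hydrolysis of the N,O-acetonide, which the Boc group and the γ-lactone survive.

Step 12
Reactants: 22 N-Boc amino alcohol
Product: 24 tert-butyl (4R)-4-[(2S,4S)-4-methyl-5-oxooxolan-2-yl]-1,2,3-oxathiazolidine-3-carboxylate 2,2-dioxide, via cyclic sulfamidite 23 (not isolated)
Conditions: SOCl2, pyridine, MeCN, −40 °C to rt; then RuCl3 (cat.), NaIO4, MeCN–H2O, 0 °C
Reagents that add atoms: thionyl chloride O=S(Cl)Cl; sodium periodate [Na+].[O-]I(=O)(=O)=O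
Why: Standard cyclic sulfamidate synthesis (ring closure with thionyl chloride, then Ru-catalysed oxidation of S(IV) to S(VI)); no carbon stereocentre takes part.

Step 13
Reactants: 15 keto γ-lactone; 24 cyclic sulfamidate
Product: 27 N-Boc amino C1,C4-diketone with 4-hydroxybutyl chain (C6 quaternary: CH2 on the ethyl face; lactone O on the arm face), via potassium enolate 25 (not isolated), via N-sulfamate salt 26 (not isolated)
Conditions: KHMDS (0.98 equiv), THF, −78 °C; 24 (1.2 equiv), THF–DMPU, −78 to 0 °C; then 1 M aq HCl, rt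
Reagents that add atoms: water O
Why: Enolate C-alkylation by SN2 ring opening of a 1,2-cyclic sulfamidate at its CH2–O carbon: C6–H is the most acidic proton, the electrophile enters on the convex face anti to Cα and to the axial methoxy group (giving the only unstrained, cis ring fusion), the CHN centre is untouched, and dilute HCl then hydrolyses N-sulfate, ketal and silyl ether but not the Boc group.

Step 14
Reactants: 27 N-Boc amino diketone alcohol
Product: 28 N-Boc amino keto diol (C4–OH cis to the arm and trans to ethyl)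
Conditions: NaBH4 (1.0 equiv), CeCl3·7H2O, MeOH, −78 °C; acetone, pH 7 buffer
Reagents that add atoms: none
Why: Luche reduction: the C1 ketone is neopentylic (quaternary C6, tertiary C2) and should be left; hydride should reach C4 from the face of ethyl and the C6 methylene, because the other face carries three substituents (Cα next door, the lactone O and the C2 chain 1,3), and this gives the more stable alcohol; buffered methanol at −78 °C avoids β-elimination of the β-acyloxy ketone.

Step 15
Reactants: 28 N-Boc amino keto diol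
Product: 29 primary mesylate of 28
Conditions: MsCl (1.05 equiv), Et3N, CH2Cl2, −30 °C
Reagents that add atoms: methanesulfonyl chloride CS(=O)(=O)Cl
Why: Selective sulfonylation of the primary alcohol, since the C4–OH flanked by two tertiary carbons does not react at low temperature.

Step 16
Reactants: 29 primary mesylate
Product: 33 target CNP0154902.3, via ammonium trifluoroacetate 30 (not isolated), via cyclic imine mesylate 31 (not isolated), via iminium mesylate 32 (not isolated)
Conditions: TFA, CH2Cl2, 0 °C; evaporation; iPr2NEt, 4 Å MS, MeCN (high dilution), 60 °C, argon; base-washed silica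
Reagents that add atoms: none
Why: Boc acidolysis, five-membered cyclic ketimine formation and 7-exo-tet N-alkylation of the imine by the mesylate; the iminium ion can lose only the C2 proton because C6 is quaternary, which gives the tetrasubstituted enamine and erases the auxiliary C2 centre.

Compound list
1 | but-2-yne-1,4-diol | OCC#CCO | starting material
2 | 4-(tert-butyldimethylsilyloxy)but-2-yn-1-ol | OCC#CCO[Si](C)(C)C(C)(C)C | intermediate
3 | (4-bromobut-2-ynyloxy)(tert-butyl)dimethylsilane | BrCC#CCO[Si](C)(C)C(C)(C)C | intermediate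
4 | 4,4-dimethoxycyclohexa-2,5-dien-1-one | COC1(OC)C=CC(=O)C=C1 | starting material
5 | diethylzinc | CC[Zn]CC | starting material
6 | ethylzinc (3S)-3-ethyl-4,4-dimethoxycyclohexa-1,5-dien-1-olate | CC[C@H]1C=C(O[Zn]CC)C=CC1(OC)OC | intermediate
7 | (2S,3S)-2-[4-(tert-butyldimethylsilyloxy)but-2-ynyl]-3-ethyl-4,4-dimethoxycyclohex-5-en-1-one | CC[C@H]1[C@H](CC#CCO[Si](C)(C)C(C)(C)C)C(=O)C=CC1(OC)OC | intermediate
8 | propanoic acid | CCC(=O)O | starting material
9 | 1,1-bis(trimethylsilyloxy)prop-1-ene | CC=C(O[Si](C)(C)C)O[Si](C)(C)C | intermediate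
10 | bis-silyl Michael adduct (arm on C5 trans to ethyl; Cα epimers) | CC[C@H]1[C@H](CC#CCO[Si](C)(C)C(C)(C)C)C(O[Si](C)(C)C)=C[C@H](C(C)C(=O)O[Si](C)(C)C)C1(OC)OC | intermediate
11 | α-bromo ketone silyl ester (C6–Br trans to the arm) | CC[C@H]1[C@H](CC#CCO[Si](C)(C)C(C)(C)C)C(=O)[C@@H](Br)[C@H](C(C)C(=O)O[Si](C)(C)C)C1(OC)OC | intermediate
12 | cis-fused keto γ-lactone, alkyne chain (Cα epimers) | CC[C@H]1[C@H](CC#CCO[Si](C)(C)C(C)(C)C)C(=O)[C@@H]2OC(=O)C(C)[C@@H]2C1(OC)OC | intermediate
13 | cis-fused keto γ-lactone, saturated chain (Cα epimers) | CC[C@H]1[C@H](CCCCO[Si](C)(C)C(C)(C)C)C(=O)[C@@H]2OC(=O)C(C)[C@@H]2C1(OC)OC | intermediate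
14 | dilithium bis-enolate of 13 | CC[C@H]1[C@H](CCCCO[Si](C)(C)C(C)(C)C)C([O-])=C2OC([O-])=C(C)[C@@H]2C1(OC)OC.[Li+].[Li+] | intermediate
15 | keto γ-lactone, single Cα epimer (methyl cis to C4) | CC[C@H]1[C@H](CCCCO[Si](C)(C)C(C)(C)C)C(=O)[C@@H]2OC(=O)[C@H](C)[C@@H]2C1(OC)OC | intermediate
16 | tert-butyl (4R)-4-formyl-2,2-dimethyl-1,3-oxazolidine-3-carboxylate | CC(C)(C)OC(=O)N1[C@@H](C=O)COC1(C)C | starting material
17 | ethyl 2-(bromomethyl)acrylate | CCOC(=O)C(=C)CBr | starting material
18 | 2-(ethoxycarbonyl)allylzinc bromide | CCOC(=O)C(=C)C[Zn]Br | intermediate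
19 | bromozinc alkoxide of the anti homoallylic alcohol | CC(C)(C)OC(=O)N1[C@@H]([C@H](CC(=C)C(=O)OCC)O[Zn]Br)COC1(C)C | intermediate
20 | tert-butyl (4R)-2,2-dimethyl-4-[(2S)-4-methylidene-5-oxooxolan-2-yl]-1,3-oxazolidine-3-carboxylate | CC(C)(C)OC(=O)N1[C@@H]([C@@H]2CC(=C)C(=O)O2)COC1(C)C | intermediate
21 | tert-butyl (4R)-2,2-dimethyl-4-[(2S,4S)-4-methyl-5-oxooxolan-2-yl]-1,3-oxazolidine-3-carboxylate | CC(C)(C)OC(=O)N1[C@@H]([C@@H]2C[C@H](C)C(=O)O2)COC1(C)C | intermediate
22 | tert-butyl N-[(1R)-2-hydroxy-1-[(2S,4S)-4-methyl-5-oxooxolan-2-yl]ethyl]carbamate | CC(C)(C)OC(=O)N[C@@H]([C@@H]1C[C@H](C)C(=O)O1)CO | intermediate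
23 | cyclic sulfamidite of 22 (sulfur epimers) | CC(C)(C)OC(=O)N1[C@@H]([C@@H]2C[C@H](C)C(=O)O2)COS1=O | intermediate
24 | tert-butyl (4R)-4-[(2S,4S)-4-methyl-5-oxooxolan-2-yl]-1,2,3-oxathiazolidine-3-carboxylate 2,2-dioxide | CC(C)(C)OC(=O)N1[C@@H]([C@@H]2C[C@H](C)C(=O)O2)COS1(=O)=O | intermediate
25 | potassium C1–C6 enolate of 15 | CC[C@H]1[C@H](CCCCO[Si](C)(C)C(C)(C)C)C([O-])=C2OC(=O)[C@H](C)[C@@H]2C1(OC)OC.[K+] | intermediate
26 | potassium N-Boc-N-sulfamate of the C6-alkylated ketal | CC[C@H]1[C@H](CCCCO[Si](C)(C)C(C)(C)C)C(=O)[C@]2(C[C@@H](N(C(=O)OC(C)(C)C)S(=O)(=O)[O-])[C@@H]3C[C@H](C)C(=O)O3)OC(=O)[C@H](C)[C@@H]2C1(OC)OC.[K+] | intermediate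
27 | N-Boc amino C1,C4-diketone with 4-hydroxybutyl chain | CC[C@H]1[C@H](CCCCO)C(=O)[C@]2(C[C@@H](NC(=O)OC(C)(C)C)[C@@H]3C[C@H](C)C(=O)O3)OC(=O)[C@H](C)[C@@H]2C1=O | intermediate
28 | N-Boc amino keto diol (C4–OH cis to the arm) | CC[C@H]1[C@H](CCCCO)C(=O)[C@]2(C[C@@H](NC(=O)OC(C)(C)C)[C@@H]3C[C@H](C)C(=O)O3)OC(=O)[C@H](C)[C@@H]2[C@@H]1O | intermediate
29 | primary mesylate of 28 | CC[C@H]1[C@H](CCCCOS(C)(=O)=O)C(=O)[C@]2(C[C@@H](NC(=O)OC(C)(C)C)[C@@H]3C[C@H](C)C(=O)O3)OC(=O)[C@H](C)[C@@H]2[C@@H]1O | intermediate
30 | ammonium trifluoroacetate from 29 | CC[C@H]1[C@H](CCCCOS(C)(=O)=O)C(=O)[C@]2(C[C@@H]([NH3+])[C@@H]3C[C@H](C)C(=O)O3)OC(=O)[C@H](C)[C@@H]2[C@@H]1O.[O-]C(=O)C(F)(F)F | intermediate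
31 | cyclic imine (1-pyrroline) mesylate | CC[C@H]1[C@H](CCCCOS(C)(=O)=O)C2=N[C@@H]([C@@H]3C[C@H](C)C(=O)O3)C[C@]24OC(=O)[C@H](C)[C@@H]4[C@@H]1O | intermediate
32 | tetracyclic iminium methanesulfonate | CC[C@H]1[C@H]2C3=[N+](CCCC2)[C@@H]([C@@H]2C[C@H](C)C(=O)O2)C[C@]32OC(=O)[C@H](C)[C@@H]2[C@@H]1O.CS(=O)(=O)[O-] | intermediate
33 | CNP0154902.3 | CC[C@H]1C2=C3N(CCCC2)[C@@H]([C@@H]2C[C@H](C)C(=O)O2)C[C@]32OC(=O)[C@H](C)[C@@H]2[C@@H]1O | target

Total step count: 16.
Longest linear sequence: 11 steps (1, 2, 3, 5, 6, 7, 8, 13, 14, 15, 16).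

Steps most likely to fail

Step 3.
- What may go wrong: C-alkylation of the zinc enolate may be slow. Proton exchange, a second ethyl transfer to the liberated enone, or SN2′ attack on the bromide could then take over.
- Fallback: the operation is divided without changing the bonds made. It sets out from 4 and 5.
- The conjugate addition is run as before. Dienolate 6 is trapped with TMSOTf as the trimethylsilyl dienol ether F1, which is isolated.
- MeLi in THF releases the lithium dienolate F2. This is alkylated with 3 in THF–DMPU at −78 to −30 °C, and the route is rejoined at 7.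

Step 13.
- What may go wrong: the tetrasubstituted enolate carbon may be too hindered for ring opening. O-alkylation, attack at sulfur or at the carbamate, alkylation through the C2 enolate, or decay of the α-acyloxy enolate could then compete.
- Fallback: the ring-opening electrophile is replaced by an open-chain primary triflate, and nitrogen is carried as an azide. It sets out from 22 and 15.
- HCl in dioxane converts 22 into the amino alcohol hydrochloride F3.
- Copper-catalysed diazo transfer with imidazole-1-sulfonyl azide gives, with retention, the azido alcohol F4.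
- Tf2O with 2,6-lutidine at −78 °C gives the azido triflate F5, which is used at once.
- Enolate 25, made from 15 as before, is alkylated by F5 at −78 °C to the azido ketal F6.
- 1 M HCl gives the azido diketone alcohol F7, Luche reduction the azido diol F8, and MsCl the azido mesylate F9.
- PPh3 in warm toluene (Staudinger reaction, then intramolecular aza-Wittig reaction) leads to 31, where the route is rejoined.

Step 14.
- What may go wrong: facial selectivity at C4 may be poor, and there may be some attack at C1.
- Fallback: kinetic hydride delivery is replaced by thermodynamic control of the carbinol centre. It sets out from 27.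
- The reduction mixture, 28 plus the C4-epimeric diol F10, is mesylated as in step 15. This gives 29 plus the C4-epimeric mesylate F11.
- The mixture is heated in toluene with a catalytic cyclopentadienone–ruthenium hydrogen-transfer complex. Reversible dehydrogenation through the keto mesylate F12 equilibrates C4.
- The wanted alcohol can sit equatorial in the chair that also keeps ethyl and chain equatorial. Its epimer must either be 1,3-diaxial to the C6 methylene group or force ethyl, chain and lactone oxygen axial. The route is rejoined at 29.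

Further compounds
F1 | step 3 | (S)-3-ethyl-4,4-dimethoxy-1-(trimethylsilyloxy)cyclohexa-1,5-diene | CC[C@H]1C=C(O[Si](C)(C)C)C=CC1(OC)OC
F2 | step 3 | lithium (3S)-3-ethyl-4,4-dimethoxycyclohexa-1,5-dien-1-olate | CC[C@H]1C=C([O-])C=CC1(OC)OC.[Li+]
F3 | step 13 | (1R)-2-hydroxy-1-[(2S,4S)-4-methyl-5-oxooxolan-2-yl]ethylammonium chloride | [NH3+][C@@H]([C@@H]1C[C@H](C)C(=O)O1)CO.[Cl-]
F4 | step 13 | (3S,5S)-5-[(1R)-1-azido-2-hydroxyethyl]-3-methyloxolan-2-one | [N-]=[N+]=N[C@@H]([C@@H]1C[C@H](C)C(=O)O1)CO
F5 | step 13 | (2R)-2-azido-2-[(2S,4S)-4-methyl-5-oxooxolan-2-yl]ethyl trifluoromethanesulfonate | [N-]=[N+]=N[C@@H]([C@@H]1C[C@H](C)C(=O)O1)COS(=O)(=O)C(F)(F)F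
F6 | step 13 | C6-alkylated azido ketal silyl ether | CC[C@H]1[C@H](CCCCO[Si](C)(C)C(C)(C)C)C(=O)[C@]2(C[C@@H](N=[N+]=[N-])[C@@H]3C[C@H](C)C(=O)O3)OC(=O)[C@H](C)[C@@H]2C1(OC)OC
F7 | step 13 | azido C1,C4-diketone alcohol | CC[C@H]1[C@H](CCCCO)C(=O)[C@]2(C[C@@H](N=[N+]=[N-])[C@@H]3C[C@H](C)C(=O)O3)OC(=O)[C@H](C)[C@@H]2C1=O
F8 | step 13 | azido keto diol | CC[C@H]1[C@H](CCCCO)C(=O)[C@]2(C[C@@H](N=[N+]=[N-])[C@@H]3C[C@H](C)C(=O)O3)OC(=O)[C@H](C)[C@@H]2[C@@H]1O
F9 | step 13 | azido keto alcohol primary mesylate | CC[C@H]1[C@H](CCCCOS(C)(=O)=O)C(=O)[C@]2(C[C@@H](N=[N+]=[N-])[C@@H]3C[C@H](C)C(=O)O3)OC(=O)[C@H](C)[C@@H]2[C@@H]1O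
F10 | step 14 | C4 epimer of diol 28 | CC[C@H]1[C@H](CCCCO)C(=O)[C@]2(C[C@@H](NC(=O)OC(C)(C)C)[C@@H]3C[C@H](C)C(=O)O3)OC(=O)[C@H](C)[C@@H]2[C@H]1O
F11 | step 14 | C4 epimer of mesylate 29 | CC[C@H]1[C@H](CCCCOS(C)(=O)=O)C(=O)[C@]2(C[C@@H](NC(=O)OC(C)(C)C)[C@@H]3C[C@H](C)C(=O)O3)OC(=O)[C@H](C)[C@@H]2[C@H]1O
F12 | step 14 | C1,C4-diketone mesylate | CC[C@H]1[C@H](CCCCOS(C)(=O)=O)C(=O)[C@]2(C[C@@H](NC(=O)OC(C)(C)C)[C@@H]3C[C@H](C)C(=O)O3)OC(=O)[C@H](C)[C@@H]2C1=O
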